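**Retrosynthetic overview**
1. The target is cut by two Wittig disconnections at C11=C12 and C11'=C12': C15 acetylenic phosphonium salt + C10 trienedial + C15 7',8'-dihydro phosphonium salt.
2. Both C15 salts come from one ring building block, (1R)-4-iodo-3,5,5-trimethylcyclohex-3-en-1-ol: Sonogashira coupling (C6–C7) with (E)-3-methylpent-2-en-4-yn-1-ol for the acetylenic half, and hydroboration/B-alkyl Suzuki coupling (C6'–C7') with the dienol made from the same enynol for the dihydro half.
3. The ring iodide comes from an acyclic (4S)-1-iodo-1-silylhepta-1,6-dien-4-ol by a proton-initiated cation–olefin cyclisation that forms C1–C6 (tertiary C1 cation attacked by C5=C6; Me3Si+ leaves from C6 where nature loses H+). The C3 hydroxyl is already in place.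
4. The acyclic precursor comes from (S)-epichlorohydrin (C2–C4 and the stereocentre), isopropenyl Grignard (C1), silylacetylene (C5, C6), Me3Al (C5 methyl) and I2.
5. Ring order: the six-membered ring is closed once (step 4) and the same product serves as ring A (acetylenic end) and ring B (dihydro end). No other ring is formed.

Assumption: the target is taken as all-E (3R,3'R)-7,8-didehydro-7',8'-dihydro-β,β-carotene-3,3'-diol, as the SMILES shows; this route has not been run, and step 4 is a proposed reaction without direct precedent.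

**Route**

Step 1
Reactants: 1 (S)-epichlorohydrin; 2 isopropenylmagnesium bromide
Product: 4 (2S)-2-(2-methylprop-2-en-1-yl)oxirane, via (2S)-1-chloro-4-methylpent-4-en-2-ol 3 (not isolated)
Conditions: 2 (1.2 equiv), CuI (5 mol%), THF, −40 → −20 °C; then H2O, powdered NaOH (3 equiv), 20 °C; distil
Reagents that add atoms: none
Why: Copper-catalysed Grignard opening (SN2) at the unsubstituted epoxide carbon followed by intramolecular Williamson closure of the chlorohydrin; no bond to the stereocentre is broken, so the configuration of 1 is carried into 4.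

Step 2
Reactants: 4 (2S)-2-(2-methylprop-2-en-1-yl)oxirane; 5 ethynyltrimethylsilane
Product: 6 (4S)-2-methyl-7-(trimethylsilyl)hept-1-en-6-yn-4-ol
Conditions: 5 (1.3 equiv), n-BuLi (1.25 equiv), THF, −78 °C; BF3·OEt2 (1.25 equiv), then 4, −78 °C, 1 h; aq. NH4Cl
Reagents that add atoms: none
Why: Yamaguchi–Hirao alkynylation, in which the BF3-activated epoxide is opened by the lithium acetylide at the terminal CH2 (SN2), leaving the carbinol stereocentre untouched.

Step 3
Reactants: 6 (4S)-2-methyl-7-(trimethylsilyl)hept-1-en-6-yn-4-ol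
Product: 8 (4S)-1-iodo-2,6-dimethyl-1-(trimethylsilyl)hepta-1,6-dien-4-ol, via alkenylalane 7 (not isolated)
Conditions: Me3Al (3.5 equiv), Cp2ZrCl2 (0.3 equiv), ClCH2CH2Cl, 0 → 50 °C, 16 h; then I2 (2.5 equiv), THF, −30 → 0 °C; aq. Na2S2O3, aq. NaOH/potassium sodium tartrate
Reagents that add atoms: trimethylaluminium, C[Al](C)C; iodine, II
Why: Negishi zirconium-catalysed methylalumination puts the methyl on the alkyne carbon remote from silicon and aluminium on the silyl-bearing carbon, and iodinolysis of the C–Al bond gives the 1-iodo-1-silylalkene; the E/Z ratio does not matter because this alkene geometry is erased in step 4, and the carbinol centre is not involved.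

Step 4
Reactants: 8 (4S)-1-iodo-2,6-dimethyl-1-(trimethylsilyl)hepta-1,6-dien-4-ol
Product: 10 (1R)-4-iodo-3,5,5-trimethylcyclohex-3-en-1-ol, via O-trimethylsilyl ether 9 (not isolated)
Conditions: Tf2NH (0.2 equiv), CH2Cl2 (0.02 M), −78 → −30 °C; then K2CO3 (0.3 equiv), MeOH, 20 °C
Reagents that add atoms: none
Why: Proposed new method: the strong acid protonates the 1,1-disubstituted alkene (Markovnikov) to the same tertiary C1 cation that a lycopene cyclase generates; in a chair-like six-membered transition state the C5=C6 π bond attacks it through the silyl-bearing carbon, giving a tertiary C5 cation stabilised by the β-C–Si bond (and by bridging iodine) that collapses by loss of Me3Si+ in place of the H+ lost in nature, so the double bond can only end up at C5=C6 and iodine stays on C6; the silyl cation is picked up by the hydroxyl (which releases the proton again, so the acid is catalytic) and is removed by methanolysis; the carbinol carbon is homoallylic to both alkenes, is never ionised, and keeps its configuration (the descriptor changes from S to R only because the CIP priorities change); the closest known reaction types are vinylsilane-terminated cation–olefin cyclisations (ipso substitution) and the acid cyclisation of pseudoionone to β-ionone.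

Step 5
Reactants: 10 (1R)-4-iodo-3,5,5-trimethylcyclohex-3-en-1-ol; 11 (2E)-3-methylpent-2-en-4-yn-1-ol
Product: 12 (2E)-5-[(4R)-4-hydroxy-2,6,6-trimethylcyclohex-1-en-1-yl]-3-methylpent-2-en-4-yn-1-ol
Conditions: 11 (1.3 equiv), Pd(PPh3)4 (5 mol%), CuI (10 mol%), Et3N (3 equiv), DMF, 50 °C, Ar
Reagents that add atoms: none
Why: Sonogashira coupling of the ring vinyl iodide with the terminal alkyne; the E geometry of the C9=C10 bond is bought in with 11, both free hydroxyls are tolerated and no stereocentre is touched.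

Step 6
Reactants: 12 (2E)-5-[(4R)-4-hydroxy-2,6,6-trimethylcyclohex-1-en-1-yl]-3-methylpent-2-en-4-yn-1-ol
Product: 13 [(2E)-5-[(4R)-4-hydroxy-2,6,6-trimethylcyclohex-1-en-1-yl]-3-methylpent-2-en-4-yn-1-yl]triphenylphosphonium bromide
Conditions: PPh3·HBr (1.05 equiv), MeOH, 20 °C, 16 h; precipitate from EtOAc
Reagents that add atoms: triphenylphosphine hydrobromide, [Br-].c1ccc(cc1)[PH+](c1ccccc1)c1ccccc1
Why: SN1-type substitution of the primary allylic alcohol, whose enyne-stabilised allyl cation is captured by PPh3 at the primary terminus; the non-allylic ring hydroxyl does not ionise under these conditions.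

Step 7
Reactants: 11 (2E)-3-methylpent-2-en-4-yn-1-ol
Product: 14 (2E)-3-methylpenta-2,4-dien-1-ol
Conditions: H2 (1 atm), Pd/CaCO3 poisoned with Pb(OAc)2 (5 wt%), quinoline, Et2O, 0 °C, stop after 1.0 equiv H2
Reagents that add atoms: none
Why: Lindlar semihydrogenation reduces the terminal alkyne to a vinyl group and leaves the trisubstituted E alkene unchanged.

Step 8
Reactants: 14 (2E)-3-methylpenta-2,4-dien-1-ol; 10 (1R)-4-iodo-3,5,5-trimethylcyclohex-3-en-1-ol
Product: 16 (2E)-5-[(4R)-4-hydroxy-2,6,6-trimethylcyclohex-1-en-1-yl]-3-methylpent-2-en-1-ol, via B-alkyl-9-BBN adduct 15 (not isolated)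
Conditions: 14 (1.5 equiv), 9-BBN-H (3.2 equiv), THF, 0 → 20 °C; then 10 (1.0 equiv), PdCl2(dppf) (5 mol%), AsPh3 (10 mol%), Cs2CO3 (4 equiv), DMF/H2O, 50 °C
Reagents that add atoms: none
Why: Anti-Markovnikov hydroboration of only the monosubstituted vinyl group by 9-BBN, then B-alkyl Suzuki–Miyaura coupling (sp3–sp2) with the ring iodide, gives the saturated C7'–C8' link; the E alkene and the stereocentre are untouched.

Step 9
Reactants: 16 (2E)-5-[(4R)-4-hydroxy-2,6,6-trimethylcyclohex-1-en-1-yl]-3-methylpent-2-en-1-ol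
Product: 17 [(2E)-5-[(4R)-4-hydroxy-2,6,6-trimethylcyclohex-1-en-1-yl]-3-methylpent-2-en-1-yl]triphenylphosphonium bromide
Conditions: PPh3·HBr (1.05 equiv), MeOH/CH2Cl2, 20 °C, 24 h
Reagents that add atoms: triphenylphosphine hydrobromide, [Br-].c1ccc(cc1)[PH+](c1ccccc1)c1ccccc1
Why: The same allylic alcohol-to-phosphonium substitution as in step 6 (prenyl-type allyl cation captured by PPh3 at the primary carbon); the secondary ring hydroxyl is inert.

Step 10
Reactants: 13 acetylenic C15 phosphonium bromide; 18 (2E,4E,6E)-2,7-dimethylocta-2,4,6-trienedial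
Product: 20 (2E,4E,6E,8E,10E)-13-[(4R)-4-hydroxy-2,6,6-trimethylcyclohex-1-en-1-yl]-2,7,11-trimethyltrideca-2,4,6,8,10-pentaen-12-ynal, via (11Z)-isomer 19 (not isolated)
Conditions: 18 (2.0 equiv), NaOMe (1.1 equiv), CH2Cl2/MeOH, 0 → 20 °C; then n-heptane, reflux, 2 h, Ar, dark; chromatography (excess 18 recovered)
Reagents that add atoms: none
Why: Wittig olefination with the allylic ylide, kept to one aldehyde group by the excess of dialdehyde, forms C11=C12 as an E/Z mixture whose hindered 11Z part relaxes thermally to E.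

Step 11
Reactants: 17 dihydro C15 phosphonium bromide; 20 C25 aldehyde
Product: 22 (3R,3'R)-7,8-didehydro-7',8'-dihydro-β,β-carotene-3,3'-diol (all-E, CNP0178054.1), via (11'Z)-isomer 21 (not isolated)
Conditions: NaOMe (1.2 equiv), CH2Cl2/MeOH, 0 → 20 °C; then n-heptane, reflux, 3 h, Ar, dark; crystallise (CH2Cl2/MeOH) or preparative HPLC
Reagents that add atoms: none
Why: A second Wittig olefination forms C11'=C12', and heating without iodine converts the hindered 11'-cis isomer to all-E while avoiding equilibration toward the 9-cis isomer that acetylenic carotenoids favour; both stereocentres are remote and unchanged.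

**Compound list**
1 | (S)-epichlorohydrin, (2S)-2-(chloromethyl)oxirane | ClC[C@@H]1CO1 | starting material
2 | isopropenylmagnesium bromide (prop-1-en-2-ylmagnesium bromide, THF solution) | CC(=C)[Mg]Br | starting material
3 | (2S)-1-chloro-4-methylpent-4-en-2-ol (present as its magnesium alkoxide) | CC(=C)C[C@H](O)CCl | intermediate (not isolated)
4 | (2S)-2-(2-methylprop-2-en-1-yl)oxirane | CC(=C)C[C@H]1CO1 | intermediate
5 | ethynyltrimethylsilane | C#C[Si](C)(C)C | starting material
6 | (4S)-2-methyl-7-(trimethylsilyl)hept-1-en-6-yn-4-ol | CC(=C)C[C@H](O)CC#C[Si](C)(C)C | intermediate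
7 | O,C-bis(dimethylalumanyl) methylalumination adduct of 6 (E/Z mixture, alkene geometry not defined) | CC(=C)C[C@H](O[Al](C)C)CC(C)=C([Al](C)C)[Si](C)(C)C | intermediate (not isolated)
8 | (4S)-1-iodo-2,6-dimethyl-1-(trimethylsilyl)hepta-1,6-dien-4-ol (E/Z mixture, alkene geometry not defined) | CC(=C)C[C@H](O)CC(C)=C(I)[Si](C)(C)C | intermediate
9 | [(1R)-4-iodo-3,5,5-trimethylcyclohex-3-en-1-yl]oxy(trimethyl)silane | CC1=C(I)C(C)(C)C[C@H](O[Si](C)(C)C)C1 | intermediate (not isolated)
10 | (1R)-4-iodo-3,5,5-trimethylcyclohex-3-en-1-ol | CC1=C(I)C(C)(C)C[C@H](O)C1 | intermediate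
11 | (2E)-3-methylpent-2-en-4-yn-1-ol | C#C/C(C)=C/CO | starting material
12 | (2E)-5-[(4R)-4-hydroxy-2,6,6-trimethylcyclohex-1-en-1-yl]-3-methylpent-2-en-4-yn-1-ol | CC1=C(C#C/C(C)=C/CO)C(C)(C)C[C@H](O)C1 | intermediate
13 | [(2E)-5-[(4R)-4-hydroxy-2,6,6-trimethylcyclohex-1-en-1-yl]-3-methylpent-2-en-4-yn-1-yl]triphenylphosphonium bromide | CC1=C(C#C/C(C)=C/C[P+](c2ccccc2)(c2ccccc2)c2ccccc2)C(C)(C)C[C@H](O)C1.[Br-] | intermediate
14 | (2E)-3-methylpenta-2,4-dien-1-ol | C=C/C(C)=C/CO | intermediate
15 | 9-BBN adduct of 14: B-alkyl-9-BBN at C5, hydroxyl carried as its O-(9-BBN) borinate | C(C/C(C)=C/COB1C2CCCC1CCC2)B1C2CCCC1CCC2 | intermediate (not isolated)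
16 | (2E)-5-[(4R)-4-hydroxy-2,6,6-trimethylcyclohex-1-en-1-yl]-3-methylpent-2-en-1-ol | CC1=C(CC/C(C)=C/CO)C(C)(C)C[C@H](O)C1 | intermediate
17 | [(2E)-5-[(4R)-4-hydroxy-2,6,6-trimethylcyclohex-1-en-1-yl]-3-methylpent-2-en-1-yl]triphenylphosphonium bromide | CC1=C(CC/C(C)=C/C[P+](c2ccccc2)(c2ccccc2)c2ccccc2)C(C)(C)C[C@H](O)C1.[Br-] | intermediate
18 | (2E,4E,6E)-2,7-dimethylocta-2,4,6-trienedial | O=C/C(C)=C/C=C/C=C(C)/C=O | starting material
19 | (2E,4E,6E,8Z,10E)-isomer of 20 (11Z in carotenoid numbering) | CC1=C(C#C/C(C)=C/C=C\C(C)=C\C=C\C=C(C)\C=O)C(C)(C)C[C@H](O)C1 | intermediate (not isolated)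
20 | (2E,4E,6E,8E,10E)-13-[(4R)-4-hydroxy-2,6,6-trimethylcyclohex-1-en-1-yl]-2,7,11-trimethyltrideca-2,4,6,8,10-pentaen-12-ynal | CC1=C(C#C/C(C)=C/C=C/C(C)=C/C=C/C=C(C)/C=O)C(C)(C)C[C@H](O)C1 | intermediate
21 | (11'Z)-isomer of 22 | CC1=C(C#C/C(C)=C/C=C/C(C)=C/C=C/C=C(C)/C=C\C=C(C)\CCC2=C(C)C[C@@H](O)CC2(C)C)C(C)(C)C[C@H](O)C1 | intermediate (not isolated)
22 | (3R,3'R)-7,8-didehydro-7',8'-dihydro-β,β-carotene-3,3'-diol, all-E | CC1=C(C#C/C(C)=C/C=C/C(C)=C/C=C/C=C(C)/C=C/C=C(\C)CCC2=C(C)C[C@@H](O)CC2(C)C)C(C)(C)C[C@H](O)C1 | target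

**Totals**
Total step count: 11.
Longest linear sequence: 8 steps (1 → 2 → 3 → 4 → 5 → 6 → 10 → 11).

**Three steps most likely to fail**

Step 4 (key cyclisation). The risks are steric crowding when the tertiary cation attacks the carbon carrying both I and SiMe3, protodesilylation of the vinylsilane, proton loss toward C2 (which would make an acid-labile allylic alcohol), and retro-Prins-type fragmentation that could erode the enantiomeric purity. The ee of 10 should be checked by chiral HPLC.
Fallback, setting out from 8 and coming back at 12: the order of coupling and cyclisation is inverted for the acetylenic half. Compound 11 is oxidised with MnO2 to (2E)-3-methylpent-2-en-4-ynal F1. Sonogashira coupling of 8 with it gives (2E,9S)-9-hydroxy-3,7,11-trimethyl-6-(trimethylsilyl)dodeca-2,6,11-trien-4-ynal F2, whose terminating carbon now carries a slim alkynyl group in place of iodine and whose enal end cannot ionise. The same Tf2NH-catalysed ipso-cyclisation gives (2E)-3-methyl-5-[(4R)-2,6,6-trimethyl-4-(trimethylsilyloxy)cyclohex-1-en-1-yl]pent-2-en-4-ynal F3. Methanolysis gives (2E)-5-[(4R)-4-hydroxy-2,6,6-trimethylcyclohex-1-en-1-yl]-3-methylpent-2-en-4-ynal F4, and NaBH4/CeCl3 reduction of the aldehyde returns to 12. The dihydro half is then taken through the fallback for step 8, which also starts at 8 and does not need 10.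

Step 8 (B-alkyl Suzuki coupling at a tetrasubstituted ring iodide flanked by a quaternary carbon). The risks are slow transmetalation, β-hydride elimination, and incomplete regioselectivity in the diene hydroboration.
Fallback, setting out from 8 and coming back at 16: the sp2–sp3 bond is made before the ring. Suzuki coupling of acyclic 8 with borane 15 gives (2E,9S)-3,7,11-trimethyl-6-(trimethylsilyl)dodeca-2,6,11-triene-1,9-diol F5. MnO2 oxidises only the allylic alcohol to (2E,9S)-9-hydroxy-3,7,11-trimethyl-6-(trimethylsilyl)dodeca-2,6,11-trienal F6, so that no ionisable allylic alcohol remains and the enal double bond is too electron-poor to cyclise further. The acid-catalysed vinylsilane-terminated cyclisation then gives (2E)-3-methyl-5-[(4R)-2,6,6-trimethyl-4-(trimethylsilyloxy)cyclohex-1-en-1-yl]pent-2-enal F7. Methanolysis gives (2E)-5-[(4R)-4-hydroxy-2,6,6-trimethylcyclohex-1-en-1-yl]-3-methylpent-2-enal F8, and NaBH4/CeCl3 reduction returns to 16.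

Step 3 (methylalumination of a silylalkyne next to a free hydroxyl). The risks are sluggish conversion and incomplete regiocontrol.
Fallback, setting out from 6 and coming back at 8: silicon is put on after the carbometalation. K2CO3/MeOH removes the alkynyl silyl group to give (4S)-2-methylhept-1-en-6-yn-4-ol F9. The well-behaved methylalumination–iodination of this terminal homopropargylic alcohol gives (1E,4S)-1-iodo-2,6-dimethylhepta-1,6-dien-4-ol F10. α-Deprotonation of the vinyl iodide (no β-hydrogen is available for elimination) with lithium 2,2,6,6-tetramethylpiperidide in the presence of Me3SiCl at −95 °C (in-situ quench) gives [(4S)-1-iodo-2,6-dimethyl-1-(trimethylsilyl)hepta-1,6-dien-4-yl]oxy(trimethyl)silane F11, and K2CO3/MeOH cleaves the O-silyl group to return to 8.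

**Further compounds**
F1 | step 4 | (2E)-3-methylpent-2-en-4-ynal | C#C/C(C)=C/C=O
F2 | step 4 | (2E,9S)-9-hydroxy-3,7,11-trimethyl-6-(trimethylsilyl)dodeca-2,6,11-trien-4-ynal (6E/Z mixture) | CC(=C)C[C@H](O)CC(C)=C(C#C/C(C)=C/C=O)[Si](C)(C)C
F3 | step 4 | (2E)-3-methyl-5-[(4R)-2,6,6-trimethyl-4-(trimethylsilyloxy)cyclohex-1-en-1-yl]pent-2-en-4-ynal | CC1=C(C#C/C(C)=C/C=O)C(C)(C)C[C@H](O[Si](C)(C)C)C1
F4 | step 4 | (2E)-5-[(4R)-4-hydroxy-2,6,6-trimethylcyclohex-1-en-1-yl]-3-methylpent-2-en-4-ynal | CC1=C(C#C/C(C)=C/C=O)C(C)(C)C[C@H](O)C1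
F5 | step 8 | (2E,9S)-3,7,11-trimethyl-6-(trimethylsilyl)dodeca-2,6,11-triene-1,9-diol (6E/Z mixture) | CC(=C)C[C@H](O)CC(C)=C(CC/C(C)=C/CO)[Si](C)(C)C
F6 | step 8 | (2E,9S)-9-hydroxy-3,7,11-trimethyl-6-(trimethylsilyl)dodeca-2,6,11-trienal (6E/Z mixture) | CC(=C)C[C@H](O)CC(C)=C(CC/C(C)=C/C=O)[Si](C)(C)C
F7 | step 8 | (2E)-3-methyl-5-[(4R)-2,6,6-trimethyl-4-(trimethylsilyloxy)cyclohex-1-en-1-yl]pent-2-enal | CC1=C(CC/C(C)=C/C=O)C(C)(C)C[C@H](O[Si](C)(C)C)C1
F8 | step 8 | (2E)-5-[(4R)-4-hydroxy-2,6,6-trimethylcyclohex-1-en-1-yl]-3-methylpent-2-enal | CC1=C(CC/C(C)=C/C=O)C(C)(C)C[C@H](O)C1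
F9 | step 3 | (4S)-2-methylhept-1-en-6-yn-4-ol | CC(=C)C[C@H](O)CC#C
F10 | step 3 | (1E,4S)-1-iodo-2,6-dimethylhepta-1,6-dien-4-ol | CC(=C)C[C@H](O)C/C(C)=C/I
F11 | step 3 | [(4S)-1-iodo-2,6-dimethyl-1-(trimethylsilyl)hepta-1,6-dien-4-yl]oxy(trimethyl)silane (E/Z mixture) | CC(=C)C[C@H](O[Si](C)(C)C)CC(C)=C(I)[Si](C)(C)C
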